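Everything rests on deleting C10 from ring A (C1–C5, C10). C10 is the one ring A carbon that carries both the lactone oxygen and C20. The precursor of the key step is a cyclopentene, the C1=C5 silyl enol ether left by the enantioselective conjugate methylation that creates C4. Dibromocarbene reinserts C10 between C1 and C5. This one operation enlarges the five-membered ring to ring A and supplies three handles: C10–Br for union with the ring C fragment, C1=O as a relay stereocentre, and C5=C10 as Claisen terminus. Claisen transfer sets C5 and shifts the alkene to C1=C10, where the C19 acid closes the lactone. Acylation then closes ring B.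

Key step: step 3

Remark on numbering: icetexane numbering is used throughout.
- Ring A = C1, C2, C3, C4, C5, C10.
- Ring B = C5, C6, C7, C8, C9, C20, C10.
- Ring C = C8, C9, C11, C12, C13, C14.
- C18 = methyl on C4 and C19 = lactone carbonyl.
- β = the face of ring A that carries the lactone bridge.

Assumption: 1 and 7 are taken as commercial (7 is an intermediate of tapinarof manufacture). In step 2 the ligand antipode that delivers the S product is used.

Step 1
Reactants: 1 3-oxocyclopent-1-ene-1-carboxylic acid
Product: 2 tert-butyl 3-oxocyclopent-1-ene-1-carboxylate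
Conditions: isobutene, cat. H2SO4, CH2Cl2, sealed flask, rt
Reagents that add atoms: isobutene, CC(C)=C
Why: Acid-catalysed addition of the carboxylic acid to isobutene (tert-butyl ester formation) installs the one ester that acid can later remove beside an ethyl ester, and no stereocentre is formed.

Step 2
Reactants: 2 tert-butyl 3-oxocyclopent-1-ene-1-carboxylate
Product: 4 tert-butyl (S)-1-methyl-3-(trimethylsilyloxy)cyclopent-2-ene-1-carboxylate, via methylzinc enolate 3 (not isolated)
Conditions: Me2Zn, Cu(OTf)2 (5 mol %), chiral sulfonate-bearing imidazolinium salt as carbene ligand precursor (5 mol %), t-BuOMe, −30 °C; then TMSOTf, −78 → 0 °C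
Reagents that add atoms: dimethylzinc, C[Zn]C; trimethylsilyl triflate, C[Si](C)(C)OS(=O)(=O)C(F)(F)F
Why: Copper-catalysed enantioselective conjugate addition of a dialkylzinc to a cyclic γ-keto ester should create the quaternary C4 (S) by catalyst-controlled face selection, and O-silylation of the zinc enolate freezes the double bond regiospecifically at C1=C5.

Step 3
Reactants: 4 tert-butyl (S)-1-methyl-3-(trimethylsilyloxy)cyclopent-2-ene-1-carboxylate
Product: 6 tert-butyl (S)-3-bromo-1-methyl-4-oxocyclohex-2-ene-1-carboxylate, via dibromocyclopropane 5 (not isolated)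
Conditions: CHBr3, KOtBu, pentane, −30 °C → rt; then toluene, 60 °C
Reagents that add atoms: bromoform, BrC(Br)Br
Why: tert-Butoxide converts bromoform into dibromocarbene, which adds in a concerted [2+1] cheletropic step to the only nucleophilic π bond, the C1=C5 silyl enol ether, and so closes the three-membered ring of 5 (C1, C5, C10). The endo C10–Br bond then ionises while the shared C1–C5 bond opens in a disrotatory two-electron electrocyclic process pushed by the siloxy oxygen, and loss of Me3SiBr from the 2-bromo-1-siloxyallyl cation gives bromoenone 6, so that ring A is not closed by a new bond but grows out of the five-membered ring by insertion of C10. The closest known reaction type is the dihalocarbene ring expansion of cyclic silyl enol ethers to 2-halocycloalk-2-enones. No lasting stereocentre is created, because the two cyclopropane stereocentres C1 and C5 return to sp2 and C4, which has no acidic or ionisable bond, keeps its configuration. The step needs regioselectivity (C10 between C1 and C5, not between C1 and C2), and this is secured by the position of the enol ether double bond fixed in step 2. It also needs the base to spare the substrate, which is secured by the lack of enolisable hydrogen next to the tert-butyl ester and by work in pentane at low temperature.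

Step 4
Reactants: 7 (4-isopropyl-3,5-dimethoxyphenyl)methanol
Product: 8 (2-bromo-4-isopropyl-3,5-dimethoxyphenyl)methanol
Conditions: NBS, MeCN, 0 °C
Reagents that add atoms: N-bromosuccinimide, O=C1CCC(=O)N1Br
Why: Electrophilic aromatic bromination should stop at the monobromide, because the two free ring positions are equivalent, each is activated by one ortho and one para methoxy group, and the first bromine deactivates the ring.

Step 5
Reactants: 8 (2-bromo-4-isopropyl-3,5-dimethoxyphenyl)methanol
Product: 9 (4-isopropyl-2,3,5-trimethoxyphenyl)methanol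
Conditions: NaOMe, CuBr (15 mol %), MeOH–DMF, 110 °C
Reagents that add atoms: sodium methoxide, C[O-].[Na+]
Why: Copper-catalysed Ullmann-type methoxylation of an aryl bromide places the future C11 oxygen para to the C14 methoxy group, which is the pair needed for the late oxidation to the quinone.

Step 6
Reactants: 9 (4-isopropyl-2,3,5-trimethoxyphenyl)methanol
Product: 10 1-(chloromethyl)-4-isopropyl-2,3,5-trimethoxybenzene
Conditions: SOCl2, CH2Cl2, 0 °C
Reagents that add atoms: thionyl chloride, O=S(Cl)Cl
Why: Chlorodehydroxylation of a benzylic alcohol through its chlorosulfite gives the chloride, which inserts zinc with less homocoupling than the bromide would.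

Step 7
Reactants: 10 1-(chloromethyl)-4-isopropyl-2,3,5-trimethoxybenzene; 6 tert-butyl (S)-3-bromo-1-methyl-4-oxocyclohex-2-ene-1-carboxylate
Product: 12 tert-butyl (S)-3-(4-isopropyl-2,3,5-trimethoxybenzyl)-1-methyl-4-oxocyclohex-2-ene-1-carboxylate, via benzylzinc chloride 11 (not isolated)
Conditions: 10, Zn dust, LiCl, THF, rt; then 6, Pd(OAc)2 (2 mol %), SPhos (4 mol %), THF, rt → 40 °C
Reagents that add atoms: none
Why: Negishi cross-coupling of a benzylic zinc reagent with the activated C10–Br bond of an α-bromoenone forms C10–C20 and unites the two fragments, while ketone, ester and C4 are untouched by the mild organozinc.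

Step 8
Reactants: 12 tert-butyl (S)-3-(4-isopropyl-2,3,5-trimethoxybenzyl)-1-methyl-4-oxocyclohex-2-ene-1-carboxylate
Product: 13 tert-butyl (1S,4R)-4-hydroxy-3-(4-isopropyl-2,3,5-trimethoxybenzyl)-1-methylcyclohex-2-ene-1-carboxylate (OH on C1 β, cis to CO2tBu)
Conditions: (S)-2-methyl-CBS-oxazaborolidine (20 mol %), BH3·SMe2, THF, −30 °C
Reagents that add atoms: none
Why: In the Corey–Bakshi–Shibata reduction the oxazaborolidine takes the α-substituted alkenyl arm (C10) as the large and C2H2 as the small group, so hydride should reach C1 from the α face and give the 1β-alcohol under reagent control.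

Step 9
Reactants: 13 tert-butyl (1S,4R)-4-hydroxy-3-(4-isopropyl-2,3,5-trimethoxybenzyl)-1-methylcyclohex-2-ene-1-carboxylate
Product: 15 tert-butyl (1S,2R)-2-(2-ethoxy-2-oxoethyl)-3-(4-isopropyl-2,3,5-trimethoxybenzyl)-1-methylcyclohex-3-ene-1-carboxylate (CH2CO2Et cis to CO2tBu, H-5 α), via ketene acetal 14 (not isolated)
Conditions: MeC(OEt)3, cat. EtCO2H, xylene, 135 °C, EtOH distilled off
Reagents that add atoms: triethyl orthoacetate, CC(OCC)(OCC)OCC
Why: In the Johnson–Claisen rearrangement orthoester exchange gives ketene acetal 14, whose suprafacial [3,3] shift hands the C1–O chirality on to C5, so that C5–C6 forms on the β face while C1 loses its oxygen and the alkene moves to C1=C10.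

Step 10
Reactants: 15 tert-butyl (1S,2R)-2-(2-ethoxy-2-oxoethyl)-3-(4-isopropyl-2,3,5-trimethoxybenzyl)-1-methylcyclohex-3-ene-1-carboxylate
Product: 17 (4S,5S,10S)-19,10-lactone ethyl ester (6-oxabicyclo[3.2.1]octan-7-one with methyl on C4, the benzyl group on C10 and CH2CO2Et on the one-carbon bridge C5, syn to the lactone bridge), via free acid 16 (not isolated)
Conditions: TFA–CH2Cl2 (1:4), 0 °C
Reagents that add atoms: none
Why: Acid cleaves only the tert-butyl ester, and Markovnikov protonation of C1=C10 at C1 gives the tertiary C10 cation, which the C19 acid held on the β face by C4 traps in a 5-exo acid-catalysed lactonisation, so C10 is set by the tether (O β) and C5 is not touched.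

Step 11
Reactants: 17 (4S,5S,10S)-19,10-lactone ethyl ester
Product: 18 (4S,5S,10S)-19,10-lactone acid (C7 carboxylic acid)
Conditions: LiOH, THF–H2O, 0 °C → rt; then 1 M HCl
Reagents that add atoms: lithium hydroxide, [Li+].[OH-]
Why: Saponification should take the unhindered primary ethyl ester much faster than the neopentyl-type lactone carbonyl C19, and any opened lactone recloses on acidification because the hydroxyl and the acid stay 1,3-diaxial.

Step 12
Reactants: 18 (4S,5S,10S)-19,10-lactone acid
Product: 20 (4S,5S,10S)-11,12,14-trimethoxy-7-oxoicetexa-8,11,13-trien-19,10-olide, via mixed anhydride 19 (not isolated)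
Conditions: TFAA, CH2Cl2, 0 °C → rt
Reagents that add atoms: none
Why: Intramolecular Friedel–Crafts acylation through the mixed trifluoroacetic anhydride closes the seven-membered ring B at C8, the only free position of ring C, which is activated by the ortho C14 and para C12 methoxy groups, without a strong acid that could ionise the lactone.

Step 13
Reactants: 20 (4S,5S,10S)-11,12,14-trimethoxy-7-oxoicetexa-8,11,13-trien-19,10-olide
Product: 21 (4S,5S,7R,10S)-7α-hydroxy-11,12,14-trimethoxyicetexa-8,11,13-trien-19,10-olide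
Conditions: (S)-2-methyl-CBS-oxazaborolidine (20 mol %), BH3·SMe2, THF, −20 °C
Reagents that add atoms: none
Why: Corey–Bakshi–Shibata reduction of a benzosuberone-type aryl alkyl ketone (aryl large, C6H2 small) should give the 7R alcohol (7α-OH) under reagent control, and the lactone is inert to borane at this temperature.

Step 14
Reactants: 21 (4S,5S,7R,10S)-7α-hydroxy-11,12,14-trimethoxyicetexa-8,11,13-trien-19,10-olide
Product: 22 (4S,5S,7R,10S)-7α-acetoxy-11,12,14-trimethoxyicetexa-8,11,13-trien-19,10-olide
Conditions: Ac2O, Et3N, cat. DMAP, CH2Cl2, 0 °C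
Reagents that add atoms: acetic anhydride, CC(=O)OC(C)=O
Why: DMAP-catalysed acylation at oxygen under basic conditions leaves the C7–O bond intact, so the configuration at C7 is retained.

Step 15
Reactants: 22 (4S,5S,7R,10S)-7α-acetoxy-11,12,14-trimethoxyicetexa-8,11,13-trien-19,10-olide
Product: 23 (4S,5S,7R,10S)-7α-acetoxy-12-methoxy-11,14-dioxoicetexa-8,12-dien-19,10-olide
Conditions: (NH4)2Ce(NO3)6, MeCN–H2O, 0 °C
Reagents that add atoms: water, O
Why: Oxidative demethylation of the para-dimethoxy pair C11/C14 by tetravalent cerium is fast at 0 °C and should give the para-quinone with the 12-methoxy group kept, before the benzylic acetate can solvolyse.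

Step 16
Reactants: 23 (4S,5S,7R,10S)-7α-acetoxy-12-methoxy-11,14-dioxoicetexa-8,12-dien-19,10-olide
Product: 24 7α-acetoxy-6,7-dihydroicetexone
Conditions: BCl3, CH2Cl2, −78 → −20 °C; then H2O
Reagents that add atoms: none
Why: In this chelation-assisted ether cleavage BCl3 binds C11=O and the neighbouring 12-methoxy oxygen of the vinylogous ester and chloride removes the methyl group at low temperature, while the acetate next to the electron-poor quinone should neither ionise nor be cleaved.

Compound list
1 | 3-oxocyclopent-1-ene-1-carboxylic acid | O=C1C=C(C(=O)O)CC1 | starting material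
2 | tert-butyl 3-oxocyclopent-1-ene-1-carboxylate | O=C1C=C(C(=O)OC(C)(C)C)CC1 | intermediate
3 | methylzinc enolate of tert-butyl (S)-1-methyl-3-oxocyclopentane-1-carboxylate (C1=C5) | C[Zn]OC1=C[C@@](C)(C(=O)OC(C)(C)C)CC1 | intermediate
4 | tert-butyl (S)-1-methyl-3-(trimethylsilyloxy)cyclopent-2-ene-1-carboxylate | C[Si](C)(C)OC1=C[C@@](C)(C(=O)OC(C)(C)C)CC1 | intermediate
5 | tert-butyl 6,6-dibromo-2-methyl-5-(trimethylsilyloxy)bicyclo[3.1.0]hexane-2-carboxylate (C4 as in 4, cyclopropane face without consequence) | C[Si](C)(C)OC12CC[C@](C)(C(=O)OC(C)(C)C)C1C2(Br)Br | intermediate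
6 | tert-butyl (S)-3-bromo-1-methyl-4-oxocyclohex-2-ene-1-carboxylate | O=C1CC[C@](C)(C(=O)OC(C)(C)C)C=C1Br | intermediate
7 | (4-isopropyl-3,5-dimethoxyphenyl)methanol | OCc1cc(OC)c(C(C)C)c(OC)c1 | starting material
8 | (2-bromo-4-isopropyl-3,5-dimethoxyphenyl)methanol | OCc1cc(OC)c(C(C)C)c(OC)c1Br | intermediate
9 | (4-isopropyl-2,3,5-trimethoxyphenyl)methanol | OCc1cc(OC)c(C(C)C)c(OC)c1OC | intermediate
10 | 1-(chloromethyl)-4-isopropyl-2,3,5-trimethoxybenzene | ClCc1cc(OC)c(C(C)C)c(OC)c1OC | intermediate
11 | (4-isopropyl-2,3,5-trimethoxybenzyl)zinc chloride | Cl[Zn]Cc1cc(OC)c(C(C)C)c(OC)c1OC | intermediate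
12 | tert-butyl (S)-3-(4-isopropyl-2,3,5-trimethoxybenzyl)-1-methyl-4-oxocyclohex-2-ene-1-carboxylate | O=C1CC[C@](C)(C(=O)OC(C)(C)C)C=C1Cc2cc(OC)c(C(C)C)c(OC)c2OC | intermediate
13 | tert-butyl (1S,4R)-4-hydroxy-3-(4-isopropyl-2,3,5-trimethoxybenzyl)-1-methylcyclohex-2-ene-1-carboxylate (OH cis to CO2tBu) | O[C@@H]1CC[C@](C)(C(=O)OC(C)(C)C)C=C1Cc2cc(OC)c(C(C)C)c(OC)c2OC | intermediate
14 | 1-ethoxyvinyl ether of 13 (mixed ketene acetal) | C=C(OCC)O[C@@H]1CC[C@](C)(C(=O)OC(C)(C)C)C=C1Cc2cc(OC)c(C(C)C)c(OC)c2OC | intermediate
15 | tert-butyl (1S,2R)-2-(2-ethoxy-2-oxoethyl)-3-(4-isopropyl-2,3,5-trimethoxybenzyl)-1-methylcyclohex-3-ene-1-carboxylate (CH2CO2Et cis to CO2tBu) | CCOC(=O)C[C@@H]1C(Cc2cc(OC)c(C(C)C)c(OC)c2OC)=CCC[C@]1(C)C(=O)OC(C)(C)C | intermediate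
16 | (1S,2R)-2-(2-ethoxy-2-oxoethyl)-3-(4-isopropyl-2,3,5-trimethoxybenzyl)-1-methylcyclohex-3-ene-1-carboxylic acid | CCOC(=O)C[C@@H]1C(Cc2cc(OC)c(C(C)C)c(OC)c2OC)=CCC[C@]1(C)C(=O)O | intermediate
17 | (4S,5S,10S)-19,10-lactone ethyl ester (bridged γ-lactone C4–C19(=O)–O–C10, H-5 α, CH2CO2Et on C5, benzyl group on C10) | CCOC(=O)C[C@@H]1[C@]2(CCC[C@]1(C)C(=O)O2)Cc3cc(OC)c(C(C)C)c(OC)c3OC | intermediate
18 | (4S,5S,10S)-19,10-lactone acid (CH2CO2H on C5) | OC(=O)C[C@@H]1[C@]2(CCC[C@]1(C)C(=O)O2)Cc3cc(OC)c(C(C)C)c(OC)c3OC | intermediate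
19 | mixed trifluoroacetic anhydride of 18 | FC(F)(F)C(=O)OC(=O)C[C@@H]1[C@]2(CCC[C@]1(C)C(=O)O2)Cc3cc(OC)c(C(C)C)c(OC)c3OC | intermediate
20 | (4S,5S,10S)-11,12,14-trimethoxy-7-oxoicetexa-8,11,13-trien-19,10-olide | O=C1C[C@@H]2[C@]3(CCC[C@]2(C)C(=O)O3)Cc4c1c(OC)c(C(C)C)c(OC)c4OC | intermediate
21 | (4S,5S,7R,10S)-7α-hydroxy-11,12,14-trimethoxyicetexa-8,11,13-trien-19,10-olide | O[C@@H]1C[C@@H]2[C@]3(CCC[C@]2(C)C(=O)O3)Cc4c1c(OC)c(C(C)C)c(OC)c4OC | intermediate
22 | (4S,5S,7R,10S)-7α-acetoxy-11,12,14-trimethoxyicetexa-8,11,13-trien-19,10-olide | CC(=O)O[C@@H]1C[C@@H]2[C@]3(CCC[C@]2(C)C(=O)O3)Cc4c1c(OC)c(C(C)C)c(OC)c4OC | intermediate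
23 | (4S,5S,7R,10S)-7α-acetoxy-12-methoxy-11,14-dioxoicetexa-8,12-dien-19,10-olide | CC(=O)O[C@@H]1C[C@@H]2[C@]3(CCC[C@]2(C)C(=O)O3)CC4=C1C(=O)C(C(C)C)=C(OC)C4=O | intermediate
24 | 7α-acetoxy-6,7-dihydroicetexone (4S,5S,7R,10S) | CC(=O)O[C@@H]1C[C@@H]2[C@]3(CCC[C@]2(C)C(=O)O3)CC2=C1C(=O)C(C(C)C)=C(O)C2=O | target

Total step count: 16. Longest linear sequence: 13 steps (steps 1–3 followed by 7–16, or equally steps 4–6 followed by 7–16).

Steps most likely to fail

**Step 3 (key step).** Carbene transfer to the enol ether may be slowed by the neighbouring quaternary C4. Desilylation by tert-butoxide and self-consumption of the carbene could then win. The fallback keeps the enlargement from five to six ring atoms but replaces the electrocyclic opening by a one-electron oxidative opening. It sets out from 4.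
- Simmons–Smith cyclopropanation (Et2Zn, CH2I2) should give the siloxycyclopropane F1.
- FeCl3 in DMF should cleave the shared C1–C5 bond to the ring-enlarged β-chloro ketone F2.
- NaOAc in MeOH should eliminate to the enone F3.
- Br2 followed by Et3N should lead through the dibromide F4 back to the route at 6.

**Step 9.** The [3,3] shift has to form C5–C6 next to the quaternary C4 and may be sluggish at 135 °C. Acid-catalysed dehydration of the allylic alcohol and thermal loss of the tert-butyl group could then compete. The fallback attaches the two-carbon unit first and rearranges an ester enolate derivative at low temperature (Ireland–Claisen). It sets out from 13.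
- Ac2O and pyridine should give the allylic acetate F5.
- LDA and TMSCl in THF at −78 °C should give the silyl ketene acetal F6.
- Warming to rt should give the silyl ester F7, and aqueous work-up the acid F8.
- EtI and K2CO3 in DMF return to the route at 15.

**Step 10.** The free C10 cation may leak. A 1,2-hydride shift from C20 would lead to a benzylic cation stabilised by the C11 methoxy group, and proton loss from C5 followed by reprotonation would erode the configuration at C5. The fallback avoids a free cation by halolactonisation. It sets out from 15.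
- I2 in MeCN at 0 °C should open an α-face iodonium ion at C10 with the tert-butyl ester carbonyl, with loss of the tert-butyl group, and give the iodolactone F9.
- Bu3SnH with AIBN in toluene should remove the iodine at C1 by radical reduction and return to the route at 17.

Further compounds
F1 | step 3 | tert-butyl 2-methyl-5-(trimethylsilyloxy)bicyclo[3.1.0]hexane-2-carboxylate, C4 as in 4 | C[Si](C)(C)OC12CC[C@](C)(C(=O)OC(C)(C)C)C1C2
F2 | step 3 | tert-butyl 2-chloro-1-methyl-4-oxocyclohexane-1-carboxylate, C4 as in 4 | O=C1CC[C@](C)(C(=O)OC(C)(C)C)C(Cl)C1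
F3 | step 3 | tert-butyl (S)-1-methyl-4-oxocyclohex-2-ene-1-carboxylate | O=C1CC[C@](C)(C(=O)OC(C)(C)C)C=C1
F4 | step 3 | tert-butyl 2,3-dibromo-1-methyl-4-oxocyclohexane-1-carboxylate, C4 as in 4 | O=C1CC[C@](C)(C(=O)OC(C)(C)C)C(Br)C1Br
F5 | step 9 | acetate of 13 | CC(=O)O[C@@H]1CC[C@](C)(C(=O)OC(C)(C)C)C=C1Cc2cc(OC)c(C(C)C)c(OC)c2OC
F6 | step 9 | trimethylsilyl ketene acetal of F5 | C=C(O[Si](C)(C)C)O[C@@H]1CC[C@](C)(C(=O)OC(C)(C)C)C=C1Cc2cc(OC)c(C(C)C)c(OC)c2OC
F7 | step 9 | trimethylsilyl ester analogue of 15 | C[Si](C)(C)OC(=O)C[C@@H]1C(Cc2cc(OC)c(C(C)C)c(OC)c2OC)=CCC[C@]1(C)C(=O)OC(C)(C)C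
F8 | step 9 | C7 carboxylic acid analogue of 15 | OC(=O)C[C@@H]1C(Cc2cc(OC)c(C(C)C)c(OC)c2OC)=CCC[C@]1(C)C(=O)OC(C)(C)C
F9 | step 10 | 1α-iodo derivative of 17 | CCOC(=O)C[C@@H]1[C@]2([C@@H](I)CC[C@]1(C)C(=O)O2)Cc3cc(OC)c(C(C)C)c(OC)c3OC
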